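The runs were generated by integration for substances that don't exist.

Start from the late end of the ochre run, where the substrate stays at 59.4%, 58.0%, 58.2%.

| setting | amber | red | ochre | west | south | north-east | south-east |
|---|---|---|---|---|---|---|---|
| substrate | 15 mM | 32 mM | 90 mM | 12 mM | 25 mM | 50 mM | 100 mM |
| activator | 26.4 mM | 26.4 mM | 26.4 mM | 26.4 mM | 26.4 mM | 26.4 mM | 26.4 mM |
| remark | run made earlier | run made earlier | run made earlier |  |  |  |  |
| time |  |  |  | 1.0 h | 1.0 h | 1.0 h | 1.0 h |

- amber (time / min: ring / %, substrate / %): 2.50: 4.0, 83.9; 8.00: 9.7, 58.9; 15.0: 16.7, 37.6; 20.0: 19.7, 31.5; 30.0: 19.6, 20.1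
- red (time / min: ring / %, substrate / %): 2.50: 2.4, 85.3; 8.00: 8.2, 60.5; 15.0: 13.8, 45.8; 20.0: 13.4, 37.7; 30.0: 16.8, 28.8
- ochre (time / min: ring / %, substrate / %): 6.00: 3.6, 72.3; 12.0: 4.5, 62.0; 20.0: 5.0, 59.4; 25.0: 6.1, 58.0; 30.0: 5.5, 58.2

(each reading ± 1 percentage point)

- percentages count the substrate that a species holds: one open dimer or self-condensation product counts as two
- steps that have been proposed: substrate + activator -> activated form; activated form -> ring; substrate + activated form -> open dimer; 2 substrate -> self-condensation product; ring <-> isomer of the product
- "hardly changes" means that all values lie within two and a half points (for a concentration: within two and a half percent of the largest)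

1. [ring] at the end for west, south, north-east, south-east, in this order
2. how that number moves from the first to the last of them (rises, then falls / rises all the way / falls all the way / falls, then rises / hardly changes)

What did the activator cost? Ochre lost 37.6 mM of substrate, more than its 26.4 mM of activator. Take that activator as used up, the limiting reagent, each unit making one activated form. A form that closes to ring costs one substrate; a form caught by substrate costs two. Setting the self-condensation product aside, the excess then counts the catches: 11.2 mM caught, 15.2 mM closed.

Where are the chances even? Closing needs no partner and catching needs a substrate, so the odds of caught to closed grow in step with [substrate]. Ochre's average [substrate], 71.2 mM, then reads 96.3 mM as the even point, the [substrate] at which a form is as likely caught as closed.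

How much closed material stands as ring? Ochre reads a share of 0.326.

Now reckon the end [ring] as share times closed, assuming the activator is used up and the loss matches ochre's. South-east, averaging 81.2 mM, gives 4.67 mM. North-east, averaging 31.2 mM, gives 6.50 mM. West holds less substrate than activator, so take its charge in place of the activator: the share times that charge reads 3.91 mM, an upper estimate. My 3 numbers climb, then come down.

The forecast says 2.7 mM, 5.2 mM, 6.5 mM, 5.2 mM, rises, then falls: past its peak the ring “falls as activator limits it and dimer wins”. My south-east lies below its value; my north-east matches it.

The flask gives 3.22 mM, 5.40 mM, 6.00 mM, 4.38 mM: rises, then falls.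

    substrate + activator → activated form (k = 0.0450 M⁻¹ s⁻¹)
    activated form → ring (k = 0.00330 s⁻¹)
    substrate + activated form → open dimer (k = 0.0390 M⁻¹ s⁻¹)
    2 substrate → self-condensation product (k = 7.20 × 10⁻⁵ M⁻¹ s⁻¹)
    ring ⇌ isomer of the product (K = 2.20, k = 0.00470 s⁻¹)

In west, ring and isomer of the product relax towards each other, both ways together, with a half-life of 1.69 min, much shorter than the 1.0 h of the run, and after 1.00 h they stand at 26.8% and 57.5%. In south-east, average [substrate] over the even point gives 0.826 caught per closed, while the end amounts, each open dimer counted as one catch, give 0.882. In north-east the same two numbers are 0.349 and 0.348.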